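(The rate constants were drawn at random within sensible limits; the run is a simulation.)

A small charge of partner has to pay for the target and also for every over-reaction, so I reckoned in fractions of the charge and watched a, the fraction of starting material left.

    starting material + partner → target, rate k1*[starting material]^0.5*[partner] (k1 = 0.24 M⁻⁰·⁵ s⁻¹)
    partner + target → over-reaction product (k2 = 0.033 M⁻¹ s⁻¹)
    starting material + protic impurity → quenched substrate (k3 = 0.023 M⁻¹ s⁻¹)

all flasks: protic impurity 0.100 M; time 4.0 min
- noon: starting material 0.20 M; partner 0.200 M (fed, over 2.5 min); all else is in the flask from the start; the feed brings no volume worth counting
- winter: starting material 0.20 M (fed, over 2.5 min); partner 0.200 M; all else is in the flask from the start; the feed brings no volume worth counting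
- spring: starting material 0.20 M; partner 0.200 M; everything together at the start

- the best flask by amount of target, in percent of the starting material charged; "all alike" if 1.5 percentage points covers them all (noon / winter / spring / all alike)
- amount of target at the end, in percent of the starting material charged, noon
- amount of target at the end, in percent of the starting material charged, winter
- amount of target at the end, in percent of the starting material charged, spring

I set the clocks of spring in a row. Against the full charge of starting material partner lives 9.32 s, the first clock, less than the 1.8 min half-life of target under full partner. So I took target to be made ahead of its attack. The quench came last, with a half-life of starting material of 5.0 min, longer than the run of 4.0 min, and at the start the step to target uses starting material 47 times as fast as the quench does. So I left the quench out of my reckoning of spring.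

Partner stands in both the making and the attack of target, so it cancels from their ratio, which is g(1 − a)/√a. The toll g, a selectivity factor, is the over-reaction constant times the root of the starting material charge over the constant of the step to target: 0.0615. Summed as a falls, the fraction paid is o = g(4/3 − 2√a + (2/3)a√a). Each over-reaction costs partner twice, once for the target it made and once for the attack. With charges equal and the quench left out, my reckoning therefore stops at a = o, with target at 1 − 2o. Rounds from 8.20% through 4.77% and 5.55% came to o = 5.35%, so I reckoned target in spring at 89.3%. Noon and winter I did not reckon.

The forecast named spring best, with noon 77%, winter 74% and spring 88.7%, a little below mine, on the ground that “Little time is left for the impurity or for over-reaction while the target is low”.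

The simulation gave spring as best, with noon 77.3%, winter 73.9% and spring 88.6%, and spring held 5.66% of over-reaction product after 4.00 min. The neighbour is spring with partner cut to 0.080 M. With the quench again left out, my reckoning there stops at a = 60.0%, and the same g gives o = 0.578%. That neighbour flask held 38.9% of target and 0.567% of over-reaction product after 4.00 min.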